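**Retrosynthetic overview**
Ring A is disconnected last at C1–C2 and C3–C4: a radical annulation inserts the two carbons of a vinylboronate (C2, C3) between a C1 radical on ring B and C4 on the C5 arm.
Enabling feature: C1 is a neopentyl CH2–I on the fully substituted C10, so its radical has only 4-exo and 5-endo modes towards the alkenes of ring B and lives long enough to be trapped intermolecularly; it lies trans to the C5 arm, and C4 is the β-carbon of a vinyl sulfone (C4=C18), so the C3 radical closes at C4 in a 6-exo-trig mode; boron on C3 is the masked hydroxyl and the sulfonylmethyl group the masked second C4 methyl.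
Ring B with C20 and the C4/C18/C19 carbons is the six-membered ring of (1S)-(−)-verbenone: conjugate addition sets C10, enolate alkylation brings the C9 side chain (from methyl hydrogen (R)-3-methylglutarate), and cleavage of the cyclobutane bond C4–C7 (a ring absent from the target) releases the isopropenyl group and the C8 ketone.
The C8 ketone becomes the C7=C8 enol triflate and then C17 by Stille hydroxymethylation; boronate oxidation and desulfonylation finish.
Ring order: ring B (chiral pool) first, ring A by the annulation.

Key step: step 10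

Remark: atoms are numbered as in labdane (ring A = C1–C5, C10; ring B = C5–C10; C17 on C8; side chain C11–C16), and commercial (1S)-(−)-verbenone is taken as enantiomerically pure (otherwise it would be made from (1S)-(−)-α-pinene).

**Route**

Step 1
Reactants: 1 methyl hydrogen (R)-3-methylglutarate
Product: 2 methyl (3R)-5-hydroxy-3-methylpentanoate
Conditions: BH3·SMe2, THF, 0 °C to rt; MeOH quench
Reagents that add atoms: none
Why: Chemoselective borane reduction of the free carboxylic acid (via the acyloxyborane) in the presence of the methyl ester; the C13 stereocentre comes from 1 and is not touched.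

Step 2
Reactants: 2 methyl (3R)-5-hydroxy-3-methylpentanoate
Product: 3 methyl (3S)-5-iodo-3-methylpentanoate
Conditions: PPh3, I2, imidazole, CH2Cl2, 0 °C to rt
Reagents that add atoms: iodine, II
Why: Appel-type iodination of the primary alcohol (SN2 on the alkoxyphosphonium ion), run at once on crude 2 to forestall lactonisation; the descriptor changes only through priority.

Step 3
Reactants: 4 (1S,5S)-(−)-verbenone; 5 vinylmagnesium bromide
Product: 6 (1S,4R,5R)-4-ethenyl-4,6,6-trimethylbicyclo[3.1.1]heptan-2-one
Conditions: CuI (10 mol %), THF, −40 to 0 °C; then 1 M HCl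
Reagents that add atoms: none
Why: Copper-catalysed conjugate addition of the Grignard reagent to the β,β-disubstituted enone from the face anti to the gem-dimethyl bridge should set quaternary C10 with the vinyl carbon (future C1) trans and the methyl cis to the bridge carbon (future C4).

Step 4
Reactants: 6 (1S,4R,5R)-4-ethenyl-4,6,6-trimethylbicyclo[3.1.1]heptan-2-one; 3 methyl (3S)-5-iodo-3-methylpentanoate
Product: 7 methyl (3R)-5-[4-ethenyl-4,6,6-trimethyl-2-oxobicyclo[3.1.1]hept-3-yl]-3-methylpentanoate (ring configured as in 6; both epimers at the alkylated carbon C9)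
Conditions: LiN(i-Pr)2, THF, −78 °C; then 3, DMPU, −78 to 0 °C
Reagents that add atoms: none
Why: Enolate C-alkylation; the ketone can enolise only towards C9 because the other α-carbon is a bridgehead, and the C9 configuration is left open here because step 7 equilibrates it.

Step 5
Reactants: 7 methyl (3R)-5-[4-ethenyl-4,6,6-trimethyl-2-oxobicyclo[3.1.1]hept-3-yl]-3-methylpentanoate
Product: 10 methyl (3R)-5-[4-(hydroxymethyl)-4,6,6-trimethyl-2-oxobicyclo[3.1.1]hept-3-yl]-3-methylpentanoate, via the secondary ozonide 8 (not isolated), via the keto aldehyde 9 (not isolated)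
Conditions: O3, CH2Cl2, −78 °C; Me2S, −78 °C to rt; then NaBH4, MeOH/CH2Cl2, −78 °C
Reagents that add atoms: ozone, O=[O+][O-]
Why: Ozonolysis cleaves the only C=C bond to the neopentyl aldehyde (C1), which NaBH4 at −78 °C should reduce chemoselectively in the presence of the hindered ketone and the ester; no stereocentre is affected.

Step 6
Reactants: 10 methyl (3R)-5-[4-(hydroxymethyl)-4,6,6-trimethyl-2-oxobicyclo[3.1.1]hept-3-yl]-3-methylpentanoate
Product: 11 methyl (3R)-5-[4-(iodomethyl)-4,6,6-trimethyl-2-oxobicyclo[3.1.1]hept-3-yl]-3-methylpentanoate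
Conditions: PPh3, I2, imidazole, toluene, 80 °C
Reagents that add atoms: iodine, II
Why: Appel iodination of the neopentyl-type primary alcohol under forcing conditions gives the radical precursor at C1 without touching a stereocentre.

Step 7
Reactants: 11 methyl (3R)-5-[4-(iodomethyl)-4,6,6-trimethyl-2-oxobicyclo[3.1.1]hept-3-yl]-3-methylpentanoate
Product: 14 methyl (3R)-5-[2-(iodomethyl)-2-methyl-6-oxo-3-(prop-1-en-2-yl)cyclohexyl]-3-methylpentanoate (side chain cis to the ring methyl; iodomethyl trans to isopropenyl), via the silyl enol ether diiodide 12 (not isolated), via the tertiary iodide ketone 13 (not isolated)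
Conditions: Me3SiI, CH2Cl2, −20 °C; 1 M HCl; then DBU, toluene, 60 °C
Reagents that add atoms: none
Why: Silyl activation of the ketone triggers the cyclobutane cleavage known for nopinones at the bond α to the carbonyl (C7–C4), giving a silyl enol ether and a tertiary iodide; after hydrolysis DBU should effect E2 elimination towards a methyl group (the C5–H is shielded by quaternary C10) and equilibrate C9 through the enol to the all-equatorial epimer with the side chain cis to the C10 methyl, while the amine base never builds up enough enolate for 3-exo displacement of the neopentyl iodide to compete with reprotonation.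

Step 8
Reactants: 14 methyl (3R)-5-[2-(iodomethyl)-2-methyl-6-oxo-3-(prop-1-en-2-yl)cyclohexyl]-3-methylpentanoate
Product: 15 methyl (3R)-5-[6-(iodomethyl)-6-methyl-5-(prop-1-en-2-yl)-2-(trifluoromethylsulfonyloxy)cyclohex-2-en-1-yl]-3-methylpentanoate
Conditions: KN(SiMe3)2, THF, −78 °C; PhNTf2, −78 to 0 °C
Reagents that add atoms: N-phenylbis(trifluoromethanesulfonimide), O=S(=O)(N(c1ccccc1)S(=O)(=O)C(F)(F)F)C(F)(F)F
Why: Kinetic enolisation should occur at the C7 methylene and not at the tertiary C9–H next to the quaternary carbon, and O-triflation of the enolate fixes the future C7=C8 double bond and locks C9.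

Step 9
Reactants: 15 methyl (3R)-5-[6-(iodomethyl)-6-methyl-5-(prop-1-en-2-yl)-2-(trifluoromethylsulfonyloxy)cyclohex-2-en-1-yl]-3-methylpentanoate
Product: 17 methyl (3R)-5-{6-(iodomethyl)-6-methyl-5-[(E)-1-(phenylsulfonyl)prop-1-en-2-yl]-2-(trifluoromethylsulfonyloxy)cyclohex-2-en-1-yl}-3-methylpentanoate, via the tertiary iodo sulfone 16 (not isolated)
Conditions: PhSO2Na, I2, EtOAc/H2O, rt, visible light; then Et3N, CH2Cl2, 0 °C
Reagents that add atoms: sodium benzenesulfinate, [Na+].[O-]S(=O)c1ccccc1
Why: Radical-chain iodosulfonylation (PhSO2I formed in the flask) should add the sulfonyl radical to the terminal carbon of the electron-rich 1,1-disubstituted alkene rather than to the electron-poor enol triflate, and Et3N removes the acidic α-sulfonyl proton (dehydroiodination) to give the conjugated E-vinyl sulfone.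

Step 10
Reactants: 17 methyl (3R)-5-{6-(iodomethyl)-6-methyl-5-[(E)-1-(phenylsulfonyl)prop-1-en-2-yl]-2-(trifluoromethylsulfonyloxy)cyclohex-2-en-1-yl}-3-methylpentanoate; 18 vinylboronic acid pinacol ester
Product: 19 methyl 4-(phenylsulfonylmethyl)-3-(pinacolboryl)-8-(trifluoromethylsulfonyloxy)-17,18-dinorlabd-7-en-15-oate (trans-decalin; boryl group equatorial on C3 and cis to the C10 methyl; C4 either configuration)
Conditions: (Me3Si)3SiH (1.3 equiv, syringe pump), AIBN (20 mol %), 18 (10 equiv), benzene, 80 °C
Reagents that add atoms: none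
Why: Radical chain annulation: the silyl radical abstracts iodine to give the neopentyl C1 radical, which adds to the unsubstituted carbon of the vinylboronate (C1–C2); the resulting α-boryl C3 radical closes ring A by 6-exo-trig addition to C4, the β-carbon of the vinyl sulfone (C3–C4), and the α-sulfonyl radical is reduced by the silane. The closest known reaction types are Giese addition of alkyl radicals to vinylboronic esters, cyclisation of α-boryl radicals onto alkenes and 6-exo cyclisation of carbon radicals onto vinyl sulfones, joined here as a radical addition–cyclisation annulation. Ring A closes through a chair-like transition state on the trans-diequatorial C1 and C4 arms of ring B, so the ring fusion (C5, C10) is trans by construction and the boryl group on C3 should take the pseudo-equatorial position, cis to the C10 methyl, away from the axial hydrogens on C1 and C5. C4 becomes quaternary; its configuration does not matter because the sulfonylmethyl group later becomes the second methyl. The step needs intermolecular addition to outrun reduction of the C1 radical and 1,5-hydrogen transfer from the C4 methyl group (large excess of boronate, slow silane addition) and cyclisation to outrun telomerisation (activated acceptor, low silane concentration); attack at C4 and not C18 is secured by the polarisation of the vinyl sulfone and the exo geometry.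

Step 11
Reactants: 19 methyl 4-(phenylsulfonylmethyl)-3-(pinacolboryl)-8-(trifluoromethylsulfonyloxy)-17,18-dinorlabd-7-en-15-oate; 20 (tributylstannyl)methanol
Product: 21 methyl 17-hydroxy-4-(phenylsulfonylmethyl)-3-(pinacolboryl)-18-norlabd-7-en-15-oate (C8 carries CH2OH in place of the triflate)
Conditions: Pd(PPh3)4 (10 mol %), LiCl, 1,4-dioxane, 100 °C
Reagents that add atoms: none
Why: Stille coupling of the enol triflate at zerovalent palladium (LiCl-assisted transmetalation) installs C17 as the allylic alcohol and should leave the alkylboronate, the sulfone and the ester untouched.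

Step 12
Reactants: 21 methyl 17-hydroxy-4-(phenylsulfonylmethyl)-3-(pinacolboryl)-18-norlabd-7-en-15-oate
Product: 22 methyl 3,17-dihydroxy-4-(phenylsulfonylmethyl)-18-norlabd-7-en-15-oate (3-OH equatorial; target configuration at C3/C5/C9/C10/C13)
Conditions: NaBO3·4H2O, THF/H2O, rt
Reagents that add atoms: sodium perborate, [Na+].[O-]OB=O
Why: Perborate oxidation of the secondary alkylboronate proceeds by 1,2-migration of carbon from boron to oxygen with retention, so the equatorial C3 alcohol follows from the C3 configuration set in step 10 under conditions mild enough for the methyl ester.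

Step 13
Reactants: 22 methyl 3,17-dihydroxy-4-(phenylsulfonylmethyl)-18-norlabd-7-en-15-oate
Product: 23 methyl (3R,5S,9S,10S,13R)-3,17-dihydroxylabd-7-en-15-oate (CNP0313905.1)
Conditions: Na(Hg) (6 %), Na2HPO4, MeOH/THF, 0 °C to rt
Reagents that add atoms: none
Why: Julia-type reductive desulfonylation (single-electron reduction of the alkyl phenyl sulfone, C–S cleavage, protonation) turns the sulfonylmethyl group into the second C4 methyl, which also removes the C4 stereocentre; the buffered medium should spare the ester and the allylic alcohol.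

**Compound list**
1 | methyl hydrogen (R)-3-methylglutarate | COC(=O)C[C@H](C)CC(=O)O | starting material
2 | methyl (3R)-5-hydroxy-3-methylpentanoate | COC(=O)C[C@H](C)CCO | intermediate
3 | methyl (3S)-5-iodo-3-methylpentanoate | COC(=O)C[C@H](C)CCI | intermediate
4 | (1S,5S)-(−)-verbenone | CC1=CC(=O)[C@H]2C[C@@H]1C2(C)C | starting material
5 | vinylmagnesium bromide | C=C[Mg]Br | starting material
6 | (1S,4R,5R)-4-ethenyl-4,6,6-trimethylbicyclo[3.1.1]heptan-2-one | C[C@]1(C=C)CC(=O)[C@H]2C[C@@H]1C2(C)C | intermediate
7 | methyl (3R)-5-[4-ethenyl-4,6,6-trimethyl-2-oxobicyclo[3.1.1]hept-3-yl]-3-methylpentanoate (C9 epimers) | C[C@]1(C=C)C(CC[C@@H](C)CC(=O)OC)C(=O)[C@H]2C[C@@H]1C2(C)C | intermediate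
8 | secondary ozonide of 7 | C[C@]1(C2OCOO2)C(CC[C@@H](C)CC(=O)OC)C(=O)[C@H]2C[C@@H]1C2(C)C | intermediate
9 | keto aldehyde (formyl in place of the ethenyl group of 7) | C[C@]1(C=O)C(CC[C@@H](C)CC(=O)OC)C(=O)[C@H]2C[C@@H]1C2(C)C | intermediate
10 | methyl (3R)-5-[4-(hydroxymethyl)-4,6,6-trimethyl-2-oxobicyclo[3.1.1]hept-3-yl]-3-methylpentanoate | C[C@]1(CO)C(CC[C@@H](C)CC(=O)OC)C(=O)[C@H]2C[C@@H]1C2(C)C | intermediate
11 | methyl (3R)-5-[4-(iodomethyl)-4,6,6-trimethyl-2-oxobicyclo[3.1.1]hept-3-yl]-3-methylpentanoate | C[C@]1(CI)C(CC[C@@H](C)CC(=O)OC)C(=O)[C@H]2C[C@@H]1C2(C)C | intermediate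
12 | methyl (3R)-5-[6-(iodomethyl)-5-(2-iodopropan-2-yl)-6-methyl-2-(trimethylsilyloxy)cyclohex-2-en-1-yl]-3-methylpentanoate | COC(=O)C[C@H](C)CCC1C(O[Si](C)(C)C)=CC[C@H](C(C)(C)I)[C@@]1(C)CI | intermediate
13 | methyl (3R)-5-[2-(iodomethyl)-3-(2-iodopropan-2-yl)-2-methyl-6-oxocyclohexyl]-3-methylpentanoate | COC(=O)C[C@H](C)CCC1C(=O)CC[C@H](C(C)(C)I)[C@@]1(C)CI | intermediate
14 | methyl (3R)-5-[2-(iodomethyl)-2-methyl-6-oxo-3-(prop-1-en-2-yl)cyclohexyl]-3-methylpentanoate (C5, C9, C10 as in the target) | COC(=O)C[C@H](C)CC[C@@H]1C(=O)CC[C@H](C(C)=C)[C@@]1(C)CI | intermediate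
15 | enol triflate of 14 (C7=C8) | COC(=O)C[C@H](C)CC[C@@H]1C(OS(=O)(=O)C(F)(F)F)=CC[C@H](C(C)=C)[C@@]1(C)CI | intermediate
16 | tertiary iodo sulfone (PhSO2–I adduct across the isopropenyl group of 15) | COC(=O)C[C@H](C)CC[C@@H]1C(OS(=O)(=O)C(F)(F)F)=CC[C@H](C(C)(I)CS(=O)(=O)c2ccccc2)[C@@]1(C)CI | intermediate
17 | (E)-vinyl sulfone enol triflate iodide | COC(=O)C[C@H](C)CC[C@@H]1C(OS(=O)(=O)C(F)(F)F)=CC[C@H](/C(C)=C/S(=O)(=O)c2ccccc2)[C@@]1(C)CI | intermediate
18 | vinylboronic acid pinacol ester | C=CB1OC(C)(C)C(C)(C)O1 | starting material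
19 | methyl 4-(phenylsulfonylmethyl)-3-(pinacolboryl)-8-(trifluoromethylsulfonyloxy)-17,18-dinorlabd-7-en-15-oate | COC(=O)C[C@H](C)CC[C@@H]1C(OS(=O)(=O)C(F)(F)F)=CC[C@@H]2C(C)(CS(=O)(=O)c3ccccc3)[C@H](B3OC(C)(C)C(C)(C)O3)CC[C@@]12C | intermediate
20 | (tributylstannyl)methanol | OC[Sn](CCCC)(CCCC)CCCC | starting material
21 | methyl 17-hydroxy-4-(phenylsulfonylmethyl)-3-(pinacolboryl)-18-norlabd-7-en-15-oate | COC(=O)C[C@H](C)CC[C@@H]1C(CO)=CC[C@@H]2C(C)(CS(=O)(=O)c3ccccc3)[C@H](B3OC(C)(C)C(C)(C)O3)CC[C@@]12C | intermediate
22 | methyl 3,17-dihydroxy-4-(phenylsulfonylmethyl)-18-norlabd-7-en-15-oate | COC(=O)C[C@H](C)CC[C@@H]1C(CO)=CC[C@@H]2C(C)(CS(=O)(=O)c3ccccc3)[C@H](O)CC[C@@]12C | intermediate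
23 | methyl (3R,5S,9S,10S,13R)-3,17-dihydroxylabd-7-en-15-oate | COC(=O)C[C@H](C)CC[C@@H]1C(CO)=CC[C@@H]2C(C)(C)[C@H](O)CC[C@@]12C | target

**Totals**
Total step count: 13. Longest linear sequence: 12 steps (1 to 23, steps 1, 2 and 4–13).

**Steps most likely to fail**

Step 10. The C1 radical or the α-boryl radical may be reduced by the silane before C–C bond formation, the C1 radical may be lost through 1,5-hydrogen transfer from the C4 methyl group, the α-boryl radical may add to further vinylboronate (telomerisation), or facial selectivity at C3 may be poor. The fallback builds ring A stepwise from 15 with known chemistry. Bu3SnH/AIBN-mediated Giese addition of the C1 radical to 18 gives the primary alkylboronate F1. NaBO3·4H2O oxidation gives the primary alcohol F2, and Dess–Martin periodinane gives the aldehyde F3. Hydrogen-atom-transfer radical cyclisation with Fe(acac)3 and PhSiH3 in ethanol at 60 °C (tertiary C4 radical from the isopropenyl group, 6-exo addition to the aldehyde) should give the 3-hydroxy-4,4-dimethyl decalin enol triflate F4. Stille coupling of F4 with 20 under the conditions of step 11 returns to the route at 23.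

Step 4. C-alkylation of the hindered, neopentyl-type enolate may be slow, so that O-alkylation or attack of the enolate on the ester of 3 competes. The fallback sets out from 6 and uses an aldol route. Alcohol 2 is oxidised with Dess–Martin periodinane to methyl (3R)-3-methyl-5-oxopentanoate F5. The lithium enolate of 6 (LiN(i-Pr)2, THF, −78 °C) adds to F5 to give the β-hydroxy ketone F6. Acid-catalysed dehydration (p-TsOH, benzene, reflux) gives the exocyclic enone F7. Conjugate reduction with [(Ph3P)CuH]6, which leaves the isolated vinyl group alone, returns to the route at 7.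

Step 9. Dehydroiodination may run towards the methyl group, or the base may move the double bond out of conjugation to the allyl sulfone, which removes the 6-exo acceptor. The fallback sets out from 15. Dihydroxylation of the electron-rich isopropenyl group with OsO4 (catalytic) and N-methylmorpholine N-oxide gives the diol F8. NaIO4 cleavage gives the methyl ketone F9. Horner–Wadsworth–Emmons olefination with the pre-formed lithium salt of diethyl [(phenylsulfonyl)methyl]phosphonate (n-BuLi, THF, −78 °C to rt) returns to the route at 17.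

Further compounds
F1 | step 10 | primary alkylboronate (CH2CH2CH2Bpin on C10 in place of the CH2I of 15) | COC(=O)C[C@H](C)CC[C@@H]1C(OS(=O)(=O)C(F)(F)F)=CC[C@H](C(C)=C)[C@@]1(C)CCCB1OC(C)(C)C(C)(C)O1
F2 | step 10 | primary alcohol from F1 | COC(=O)C[C@H](C)CC[C@@H]1C(OS(=O)(=O)C(F)(F)F)=CC[C@H](C(C)=C)[C@@]1(C)CCCO
F3 | step 10 | aldehyde from F2 | COC(=O)C[C@H](C)CC[C@@H]1C(OS(=O)(=O)C(F)(F)F)=CC[C@H](C(C)=C)[C@@]1(C)CCC=O
F4 | step 10 | 3-hydroxy-4,4-dimethyl decalin enol triflate | COC(=O)C[C@H](C)CC[C@@H]1C(OS(=O)(=O)C(F)(F)F)=CC[C@@H]2C(C)(C)[C@H](O)CC[C@@]12C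
F5 | step 4 | methyl (3R)-3-methyl-5-oxopentanoate | COC(=O)C[C@H](C)CC=O
F6 | step 4 | aldol adduct of 6 and F5 | C[C@]1(C=C)C(C(O)C[C@@H](C)CC(=O)OC)C(=O)[C@H]2C[C@@H]1C2(C)C
F7 | step 4 | exocyclic enone from F6 | C[C@]1(C=C)C(=CC[C@@H](C)CC(=O)OC)C(=O)[C@H]2C[C@@H]1C2(C)C
F8 | step 9 | diol from the isopropenyl group of 15 | COC(=O)C[C@H](C)CC[C@@H]1C(OS(=O)(=O)C(F)(F)F)=CC[C@H](C(C)(O)CO)[C@@]1(C)CI
F9 | step 9 | methyl ketone (acetyl on C5) | COC(=O)C[C@H](C)CC[C@@H]1C(OS(=O)(=O)C(F)(F)F)=CC[C@H](C(C)=O)[C@@]1(C)CI
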